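The tetrahydropyran-4-one ring (O1, C2 to C6) is opened at two bonds, C3–C4 and O1–C2. The feature exploited is that C2–C3 maps onto the vinyl group of an O-protected 4-vinylguaiacol: inner carbon C2 bears ring oxygen O1, terminal carbon C3 bears the C4 carbonyl. In one mediated anodic operation a 2-oxo carboxylate loses CO2, its acyl radical adds to the styrene terminus, the benzylic radical is oxidised to a cation, and the C6 hydroxyl closes the ring, setting C2 cis to C6. The precursor is an open-chain lithium 4-hydroxy-2-oxohexanoate with a silylated C1′ oxygen and a benzyl-protected phenol, reached from O-benzyl-L-tyrosine by a Felkin-controlled pyruvate aldol addition.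

Key step: step 9

Remarks on the chemistry
- Configuration check: with O1, C2 (guaiacyl), C3, C4 (C=O), C5, C6 and side chain C1′ (carbinol), C2′ (CH2Ar), the target SMILES reads (2S,6R,1′S). The ring is 2,6-cis and the C6–O/C1′–O pair is anti. An (S)-2-silyloxy aldehyde under Felkin control gives exactly this anti pair, (4R,5S) in the open-chain precursor.
- Assumption: O-benzyl-L-tyrosine, 2-methoxy-4-vinylphenol and ethyl pyruvate are taken as commercial.
- Protecting group on the guaiacol oxygen: a benzyl carbonate is used. It is as electron-withdrawing as an ester, but it falls in the final hydrogenolysis, so the base-sensitive pyranone never meets base.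
- Form of the precursor: the 2-oxo acid is handled only as its lithium salt, because the free acid can close to a five-membered lactone.
- Conditions of the electrolysis: AcOH feeds the cathode so that no base builds up. A triarylamine mediator keeps the working potential below that of the styrene and the benzyloxyarene.

Step 1
Reactants: 1 O-benzyl-L-tyrosine
Product: 3 (S)-3-[4-(benzyloxy)phenyl]-2-hydroxypropanoic acid, via α-lactone 2 (not isolated)
Conditions: NaNO2, 1 M aq H2SO4, 1,4-dioxane, 0 °C to rt
Reagents that add atoms: water, O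
Why: Diazotisation of an α-amino acid with hydroxy-de-amination, in which the carboxylate expels N2 with inversion to give α-lactone 2 and water opens it with a second inversion, so the S configuration (future C1′) is retained.

Step 2
Reactants: 3 (S)-3-[4-(benzyloxy)phenyl]-2-hydroxypropanoic acid
Product: 4 methyl (S)-3-[4-(benzyloxy)phenyl]-2-hydroxypropanoate
Conditions: MeOH, H2SO4 (cat.), reflux
Reagents that add atoms: methanol, CO
Why: Fischer esterification, which leaves the stereocentre untouched and is tolerated by the aryl benzyl ether.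

Step 3
Reactants: 4 methyl (S)-3-[4-(benzyloxy)phenyl]-2-hydroxypropanoate
Product: 5 methyl (S)-3-[4-(benzyloxy)phenyl]-2-(tert-butyldimethylsilyloxy)propanoate
Conditions: TBSCl, imidazole, DMF, rt
Reagents that add atoms: tert-butyldimethylsilyl chloride, CC(C)(C)[Si](C)(C)Cl
Why: Imidazole-promoted O-silylation of a secondary alcohol, which installs the bulky, non-chelating ether that enforces Felkin control in step 6.

Step 4
Reactants: 5 methyl (S)-3-[4-(benzyloxy)phenyl]-2-(tert-butyldimethylsilyloxy)propanoate
Product: 7 (S)-3-[4-(benzyloxy)phenyl]-2-(tert-butyldimethylsilyloxy)propanal, via aluminium hemiacetal 6 (not isolated)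
Conditions: iBu2AlH (1.1 equiv), CH2Cl2, −78 °C; MeOH, then aq potassium sodium tartrate
Reagents that add atoms: none
Why: Partial reduction of an ester with iBu2AlH, in which hemiacetal 6 persists at −78 °C and collapses to the aldehyde only on work-up so over-reduction is avoided, and 7 is used crude to prevent epimerisation.

Step 5
Reactants: 8 ethyl pyruvate
Product: 9 ethyl 2-(trimethylsilyloxy)acrylate
Conditions: TMSOTf, Et3N, Et2O, 0 °C; distillation
Reagents that add atoms: trimethylsilyl triflate, C[Si](C)(C)OS(=O)(=O)C(F)(F)F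
Why: Soft enolisation and O-silylation of a ketone (silyl enol ether formation), unambiguous because only the methyl side of the pyruvate can enolise.

Step 6
Reactants: 7 (S)-3-[4-(benzyloxy)phenyl]-2-(tert-butyldimethylsilyloxy)propanal; 9 ethyl 2-(trimethylsilyloxy)acrylate
Product: 11 ethyl (4R,5S)-6-[4-(benzyloxy)phenyl]-5-(tert-butyldimethylsilyloxy)-4-hydroxy-2-oxohexanoate, via difluoroboron aldolate 10 (not isolated)
Conditions: BF3·OEt2 (1.1 equiv), CH2Cl2, −78 °C; pH 7 phosphate buffer
Reagents that add atoms: none
Why: Mukaiyama aldol addition under monodentate BF3 activation, where chelation is impossible and the enol silane attacks through a polar Felkin–Anh transition state (C–OSi bond perpendicular to C=O, approach past H), setting the new carbinol C4 as R, anti to the S centre C5, before aldolate 10 is hydrolysed on work-up.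

Step 7
Reactants: 11 ethyl (4R,5S)-6-[4-(benzyloxy)phenyl]-5-(tert-butyldimethylsilyloxy)-4-hydroxy-2-oxohexanoate
Product: 12 lithium (4R,5S)-6-[4-(benzyloxy)phenyl]-5-(tert-butyldimethylsilyloxy)-4-hydroxy-2-oxohexanoate
Conditions: LiOH·H2O (1.0 equiv), THF/H2O, 0 °C, short contact; freeze-drying
Reagents that add atoms: lithium hydroxide, [Li+].[OH-]
Why: Saponification of a 2-oxo ester, an unusually electrophilic ester that one equivalent of hydroxide should consume at 0 °C faster than retro-aldol cleavage or silyl migration can set in, and the resulting carboxylate cannot lactonise.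

Step 8
Reactants: 13 2-methoxy-4-vinylphenol
Product: 14 benzyl 2-methoxy-4-vinylphenyl carbonate
Conditions: CbzCl, Et3N, CH2Cl2, 0 °C
Reagents that add atoms: benzyl chloroformate, O=C(Cl)OCc1ccccc1
Why: O-acylation of a phenol with a chloroformate (mixed carbonate formation), which masks the oxidisable phenol and lowers the electron density of the styrene.

Step 9
Reactants: 12 lithium (4R,5S)-6-[4-(benzyloxy)phenyl]-5-(tert-butyldimethylsilyloxy)-4-hydroxy-2-oxohexanoate; 14 benzyl 2-methoxy-4-vinylphenyl carbonate
Product: 18 benzyl 4-[(2S,6R)-6-{(1S)-2-[4-(benzyloxy)phenyl]-1-(tert-butyldimethylsilyloxy)ethyl}-4-oxooxan-2-yl]-2-methoxyphenyl carbonate, via acyl radical 15 (not isolated), via benzylic radical 16 (not isolated), via benzylic cation 17 (not isolated)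
Conditions: undivided cell, reticulated vitreous carbon anode, Pt cathode, constant current, 2.2 F/mol; (4-BrC6H4)3N (20 mol %), AcOH (1.1 equiv), nBu4NBF4 (0.1 M), MeCN/CH2Cl2, 3 Å MS, 0 °C; 14 (3 equiv), 12 added slowly in MeCN
Reagents that add atoms: none
Why: Proposed new method: the anodically generated aminium radical cation of (4-BrC6H4)3N removes one electron from the 2-oxo carboxylate of 12, CO2 departs, and the nucleophilic acyl radical 15 (centred on the future C4) adds to the CH2 terminus of 14 to make C3–C4 and benzylic radical 16, which a second aminium oxidises to cation 17 (radical-polar crossover). The closest known reaction types are decarboxylative acyl-radical additions of 2-oxo acids to styrenes and anodic or photoredox alkoxy-functionalisations of styrenes in which an oxidised benzylic radical is trapped by an alcohol, whereas a hydroxyl built into the acyl donor that turns the sequence into a formal [4+2] pyranone annulation has not been shown. The ring (O1, C2 to C6) closes when the C6 hydroxyl attacks C2 of 17, a six-membered closure that is 6-exo-trig with respect to the arene-delocalised C2–C(ipso) π bond, and the proton released is reduced to H2 at the cathode together with that of AcOH, so neither acid nor base accumulates. The new stereocentre C2 (S) is controlled by the resident C6 centre through a chair transition state that places the aryl group and the C6 side chain equatorial (2,6-cis), and loss of H3 from 17 would only give the (E)-hydroxy enone, which closes by oxa-Michael addition to the same thermodynamically preferred cis isomer. The step needs the carboxylate to be oxidised ahead of the styrene and the benzyloxyarene, which the electron-withdrawing carbonate on the guaiacol oxygen and the low, fixed potential of the mediator secure, and it needs radical addition to outrun oxidation of 15 to an acylium ion, decarbonylation and dimerisation, which homogeneous radical generation, excess 14 and slow addition of 12 secure. Regiochemistry follows from attack at the unsubstituted alkene carbon, the only mode that gives a benzylic radical.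

Step 10
Reactants: 18 benzyl 4-[(2S,6R)-6-{(1S)-2-[4-(benzyloxy)phenyl]-1-(tert-butyldimethylsilyloxy)ethyl}-4-oxooxan-2-yl]-2-methoxyphenyl carbonate
Product: 19 benzyl 4-[(2S,6R)-6-{(1S)-2-[4-(benzyloxy)phenyl]-1-hydroxyethyl}-4-oxooxan-2-yl]-2-methoxyphenyl carbonate
Conditions: HF·pyridine, pyridine, THF, 0 °C to rt (plastic vessel)
Reagents that add atoms: none
Why: Fluoride-driven desilylation in a buffered, weakly acidic medium, which spares the carbonate, the benzyl ether and the retro-oxa-Michael-prone pyranone, while the still acylated guaiacol ring keeps the benzylic C2–O1 bond from ionising.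

Step 11
Reactants: 19 benzyl 4-[(2S,6R)-6-{(1S)-2-[4-(benzyloxy)phenyl]-1-hydroxyethyl}-4-oxooxan-2-yl]-2-methoxyphenyl carbonate
Product: 21 (2S,6R)-2-(4-hydroxy-3-methoxyphenyl)-6-[(1S)-1-hydroxy-2-(4-hydroxyphenyl)ethyl]oxan-4-one, via aryl hydrogen carbonate 20 (not isolated)
Conditions: H2 (1 atm), 10% Pd/C, EtOAc, rt, stopped after uptake of two equivalents
Reagents that add atoms: none
Why: Catalytic hydrogenolysis of both O-benzyl groups under neutral conditions, after which aryl hydrogen carbonate 20 loses CO2 spontaneously, while the hindered secondary ring ether C2–O1, the ketone and all three stereocentres should remain untouched in the aprotic solvent.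

Compound list
1 | O-benzyl-L-tyrosine, (S)-2-amino-3-[4-(benzyloxy)phenyl]propanoic acid | N[C@@H](Cc1ccc(OCc2ccccc2)cc1)C(=O)O | starting material
2 | (R)-3-[4-(benzyloxy)benzyl]oxiran-2-one (α-lactone) | O=C1O[C@@H]1Cc1ccc(OCc2ccccc2)cc1 | intermediate (not isolated)
3 | (S)-3-[4-(benzyloxy)phenyl]-2-hydroxypropanoic acid | O[C@@H](Cc1ccc(OCc2ccccc2)cc1)C(=O)O | intermediate
4 | methyl (S)-3-[4-(benzyloxy)phenyl]-2-hydroxypropanoate | O[C@@H](Cc1ccc(OCc2ccccc2)cc1)C(=O)OC | intermediate
5 | methyl (S)-3-[4-(benzyloxy)phenyl]-2-(tert-butyldimethylsilyloxy)propanoate | CC(C)(C)[Si](C)(C)O[C@@H](Cc1ccc(OCc2ccccc2)cc1)C(=O)OC | intermediate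
6 | diisobutylaluminium hemiacetal of 5 (hemiacetal carbon undefined) | CC(C)(C)[Si](C)(C)O[C@@H](Cc1ccc(OCc2ccccc2)cc1)C(OC)O[Al](CC(C)C)CC(C)C | intermediate (not isolated)
7 | (S)-3-[4-(benzyloxy)phenyl]-2-(tert-butyldimethylsilyloxy)propanal | CC(C)(C)[Si](C)(C)O[C@@H](Cc1ccc(OCc2ccccc2)cc1)C=O | intermediate
8 | ethyl pyruvate | CCOC(=O)C(C)=O | starting material
9 | ethyl 2-(trimethylsilyloxy)acrylate | CCOC(=O)C(=C)O[Si](C)(C)C | intermediate
10 | O4-difluoroboryl aldolate of 11 | CCOC(=O)C(=O)C[C@H]([C@@H](O[Si](C)(C)C(C)(C)C)Cc1ccc(OCc2ccccc2)cc1)OB(F)F | intermediate (not isolated)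
11 | ethyl (4R,5S)-6-[4-(benzyloxy)phenyl]-5-(tert-butyldimethylsilyloxy)-4-hydroxy-2-oxohexanoate | CCOC(=O)C(=O)C[C@H]([C@@H](O[Si](C)(C)C(C)(C)C)Cc1ccc(OCc2ccccc2)cc1)O | intermediate
12 | lithium (4R,5S)-6-[4-(benzyloxy)phenyl]-5-(tert-butyldimethylsilyloxy)-4-hydroxy-2-oxohexanoate | [Li+].[O-]C(=O)C(=O)C[C@H]([C@@H](O[Si](C)(C)C(C)(C)C)Cc1ccc(OCc2ccccc2)cc1)O | intermediate (key-step precursor)
13 | 2-methoxy-4-vinylphenol (4-vinylguaiacol) | COc1cc(C=C)ccc1O | starting material
14 | benzyl 2-methoxy-4-vinylphenyl carbonate | COc1cc(C=C)ccc1OC(=O)OCc1ccccc1 | intermediate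
15 | (3R,4S)-5-[4-(benzyloxy)phenyl]-4-(tert-butyldimethylsilyloxy)-3-hydroxypentanoyl radical | O=[C]C[C@H]([C@@H](O[Si](C)(C)C(C)(C)C)Cc1ccc(OCc2ccccc2)cc1)O | intermediate (not isolated)
16 | open-chain benzylic radical at C2 (adduct of 15 to 14) | COc1cc([CH]CC(=O)C[C@H]([C@@H](O[Si](C)(C)C(C)(C)C)Cc2ccc(OCc3ccccc3)cc2)O)ccc1OC(=O)OCc1ccccc1 | intermediate (not isolated)
17 | open-chain benzylic cation at C2 | COc1cc([CH+]CC(=O)C[C@H]([C@@H](O[Si](C)(C)C(C)(C)C)Cc2ccc(OCc3ccccc3)cc2)O)ccc1OC(=O)OCc1ccccc1 | intermediate (not isolated)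
18 | benzyl 4-[(2S,6R)-6-{(1S)-2-[4-(benzyloxy)phenyl]-1-(tert-butyldimethylsilyloxy)ethyl}-4-oxooxan-2-yl]-2-methoxyphenyl carbonate | COc1cc([C@@H]2CC(=O)C[C@H]([C@@H](O[Si](C)(C)C(C)(C)C)Cc3ccc(OCc4ccccc4)cc3)O2)ccc1OC(=O)OCc1ccccc1 | intermediate (key-step product)
19 | benzyl 4-[(2S,6R)-6-{(1S)-2-[4-(benzyloxy)phenyl]-1-hydroxyethyl}-4-oxooxan-2-yl]-2-methoxyphenyl carbonate | COc1cc([C@@H]2CC(=O)C[C@H]([C@@H](O)Cc3ccc(OCc4ccccc4)cc3)O2)ccc1OC(=O)OCc1ccccc1 | intermediate
20 | aryl hydrogen carbonate of the target | COc1cc([C@@H]2CC(=O)C[C@H]([C@@H](O)Cc3ccc(O)cc3)O2)ccc1OC(=O)O | intermediate (not isolated)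
21 | (2S,6R)-2-(4-hydroxy-3-methoxyphenyl)-6-[(1S)-1-hydroxy-2-(4-hydroxyphenyl)ethyl]oxan-4-one (CNP0222055.1) | COc1cc([C@@H]2CC(=O)C[C@H]([C@@H](O)Cc3ccc(O)cc3)O2)ccc1O | target

Total step count: 11
Longest linear sequence: 9 steps (1, 2, 3, 4, 6, 7, 9, 10, 11)

Steps most likely to fail

1. Step 9.
- What may go wrong: further oxidation of the acyl radical to an acylium ion before it meets the alkene, loss of CO from the acyl radical, chain growth of the styrene, or closure of protonated precursor to a five-membered lactone.
- Fallback (known chemistry, sets out from aldehyde 7 and comes back at pyranone 18): commercial dehydrozingerone is treated with CbzCl and Et3N to give benzyl 2-methoxy-4-[(E)-3-oxobut-1-enyl]phenyl carbonate F1. TMSOTf and Et3N convert it into benzyl 2-methoxy-4-[(E)-3-(trimethylsilyloxy)buta-1,3-dienyl]phenyl carbonate F2. A BF3·OEt2-mediated Mukaiyama aldol addition of this diene to 7, under the same Felkin control as in step 6, should give benzyl 4-[(1E,5R,6S)-7-[4-(benzyloxy)phenyl]-6-(tert-butyldimethylsilyloxy)-5-hydroxy-3-oxohept-1-enyl]-2-methoxyphenyl carbonate F3. A 6-endo-trig oxa-Michael cyclisation catalysed by p-toluenesulfonic acid monohydrate in CH2Cl2, run under thermodynamic control, should then deliver the 2,6-cis pyranone 18.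

2. Step 6.
- What may go wrong: sluggish addition of the electron-poor enol silane, poor facial selectivity, and lactonisation of the adduct during work-up or chromatography.
- Fallback (sets out from aldehyde 7 and comes back at ester 11): a Barbier-type addition of ethyl 2-(bromomethyl)acrylate to 7 with indium metal in THF/H2O uses a more nucleophilic allylmetal. The non-chelating silyl ether should again direct Felkin (anti) attack, giving ethyl (4R,5S)-6-[4-(benzyloxy)phenyl]-5-(tert-butyldimethylsilyloxy)-4-hydroxy-2-methylidenehexanoate F4. This is a robust homoallylic alcohol on which diastereomers can be separated. Ozonolysis (O3, CH2Cl2, −78 °C, then Me2S) then unmasks the 2-oxo group under neutral conditions to give 11.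

3. Step 7.
- What may go wrong: retro-aldol cleavage, β-elimination of the C4 hydroxyl, migration of the silyl group from O5 to O4, or closure to the enolisable 2-oxo lactone while hydroxide is present.
- Fallback (sets out from aldehyde 7 and comes back at lithium salt 12): the ester is exchanged for one that is cleaved without base. Pyruvic acid and allyl alcohol (p-toluenesulfonic acid, azeotropic water removal) give allyl pyruvate F5. TMSOTf and Et3N give allyl 2-(trimethylsilyloxy)acrylate F6. The BF3·OEt2 aldol addition to 7 gives allyl (4R,5S)-6-[4-(benzyloxy)phenyl]-5-(tert-butyldimethylsilyloxy)-4-hydroxy-2-oxohexanoate F7. A Tsuji–Trost-type deallylation with catalytic Pd(PPh3)4 (zerovalent palladium) and lithium 2-ethylhexanoate in EtOAc then transfers the allyl group to the added carboxylate and should precipitate 12 directly.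

Further compounds
F1 | step 9 | benzyl 2-methoxy-4-[(E)-3-oxobut-1-enyl]phenyl carbonate | COc1cc(/C=C/C(C)=O)ccc1OC(=O)OCc1ccccc1
F2 | step 9 | benzyl 2-methoxy-4-[(E)-3-(trimethylsilyloxy)buta-1,3-dienyl]phenyl carbonate | COc1cc(/C=C/C(=C)O[Si](C)(C)C)ccc1OC(=O)OCc1ccccc1
F3 | step 9 | benzyl 4-[(1E,5R,6S)-7-[4-(benzyloxy)phenyl]-6-(tert-butyldimethylsilyloxy)-5-hydroxy-3-oxohept-1-enyl]-2-methoxyphenyl carbonate | COc1cc(/C=C/C(=O)C[C@H]([C@@H](O[Si](C)(C)C(C)(C)C)Cc2ccc(OCc3ccccc3)cc2)O)ccc1OC(=O)OCc1ccccc1
F4 | step 6 | ethyl (4R,5S)-6-[4-(benzyloxy)phenyl]-5-(tert-butyldimethylsilyloxy)-4-hydroxy-2-methylidenehexanoate | CCOC(=O)C(=C)C[C@H]([C@@H](O[Si](C)(C)C(C)(C)C)Cc1ccc(OCc2ccccc2)cc1)O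
F5 | step 7 | allyl pyruvate | C=CCOC(=O)C(C)=O
F6 | step 7 | allyl 2-(trimethylsilyloxy)acrylate | C=CCOC(=O)C(=C)O[Si](C)(C)C
F7 | step 7 | allyl (4R,5S)-6-[4-(benzyloxy)phenyl]-5-(tert-butyldimethylsilyloxy)-4-hydroxy-2-oxohexanoate | C=CCOC(=O)C(=O)C[C@H]([C@@H](O[Si](C)(C)C(C)(C)C)Cc1ccc(OCc2ccccc2)cc1)O
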